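**Assumption:** the target (5‑demethoxyubiquinone‑10, C58H88O3) has no stereocentres. I read "single enantiomer" as the single all‑E isomer, meaning nine E trisubstituted alkenes.

## Retrosynthetic overview
1. The quinone comes from the para‑unsubstituted phenol 9 by aerobic oxidation in the last step, with no protecting groups.
2. The aryl–allyl bond comes from sodium 2‑methoxy‑5‑methylphenoxide plus all‑E‑decaprenyl bromide. The phenol's only free ortho carbon is the one required.
3. Decaprenyl (C50) comes from solanesol (C45, eight E alkenes purchased) + C3 (TMS‑propyne) + CH3 (Me3Al) + CH2O. The ninth E alkene is set by syn‑methylalumination.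
4. No ring is constructed. The single six‑membered ring is purchased as the arene and becomes the quinone in the final step.

## Route

**Step 1**
- Reactants: 1, solanesol (all‑E nonaprenol)
- Product: 2, all‑E‑solanesyl bromide (used crude)
- Conditions: PBr3 (0.4 equiv), cat. pyridine, Et2O/hexane, −10 → 0 °C, dark
- Reagents that add atoms: phosphorus tribromide, BrP(Br)Br
- Why: PBr3 bromination is an SN2 displacement of the phosphite ester at a primary allylic carbon, and at low temperature it proceeds without allylic transposition or E/Z erosion.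

**Step 2** (one pot, two operations)
- Reactants: 2, solanesyl bromide; 3, 1‑(trimethylsilyl)propyne
- Product: 5, all‑E‑6,10,14,18,22,26,30,34,38‑nonamethylnonatriaconta‑5,9,13,17,21,25,29,33,37‑nonaen‑1‑yne (C48H76), formed via C‑silyl enyne 4, which is not isolated
- Conditions: 3, n‑BuLi, THF, −78 → −20 °C; add 2, −78 → 0 °C; then NaOEt/EtOH, 60 °C
- Reagents that add atoms: 1‑(trimethylsilyl)propyne, CC#C[Si](C)(C)C (only its CH2C≡CH unit is retained)
- Why: In this Corey–Kirst propargylation, lithiated TMS‑propyne attacks through its propargylic carbon in an SN2 reaction on the allylic bromide, and ethoxide protodesilylation then frees the terminal alkyne without touching the alkenes.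

**Step 3**
- Reactants: 5, terminal enyne
- Product: 6, all‑E‑decaprenol (C50H82O)
- Conditions: Me3Al (2 equiv), Cp2ZrCl2 (0.25 equiv), ClCH2CH2Cl, 0 → 23 °C; evaporate volatiles; hexane/THF, n‑BuLi, −78 → 0 °C; (CH2O)n (5 equiv), 23 °C; Rochelle salt work‑up; chromatography removes about 5 % regioisomer
- Reagents that add atoms: trimethylaluminium, C[Al](C)C (adds CH3); paraformaldehyde, C=O (adds CH2O)
- Why: Negishi Zr‑catalysed methylalumination adds Me and Al syn across only the terminal alkyne (≥98 % E), the trisubstituted alkenes are inert, and the derived alanate captures formaldehyde with retention, which sets the ninth E alkene.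

**Step 4**
- Reactants: 6, decaprenol
- Product: 7, all‑E‑decaprenyl bromide (used crude)
- Conditions: PBr3 (0.4 equiv), cat. pyridine, Et2O/hexane, −10 → 0 °C, dark
- Reagents that add atoms: phosphorus tribromide, BrP(Br)Br
- Why: This is the same SN2 PBr3 bromination of a primary allylic alcohol as in step 1, so the geometry is retained.

**Step 5**
- Reactants: 7, decaprenyl bromide; 8, 2‑methoxy‑5‑methylphenol (3 equiv)
- Product: 9, 2‑[(all‑E)‑decaprenyl]‑6‑methoxy‑3‑methylphenol (C58H90O2)
- Conditions: 8, NaH (2.9 equiv), toluene, 0 → 23 °C (suspension); add 7 in toluene, 23 → 40 °C; aq. NH4Cl (no acid); chromatography separates the O‑alkyl ether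
- Reagents that add atoms: none beyond the two listed reactants
- Why: In this Claisen/Kornblum ortho‑C‑alkylation, the tight‑ion‑pair sodium phenoxide in a non‑polar medium delivers the allylic bromide by SN2 (α‑attack, E retained) to the only free ortho carbon (C6 of 8), and the excess phenoxide suppresses over‑alkylation.

**Step 6**
- Reactants: 9, decaprenyl phenol
- Product: 10, target, 2‑[(all‑E)‑decaprenyl]‑6‑methoxy‑3‑methyl‑1,4‑benzoquinone (C58H88O3)
- Conditions: Co(salen) (salcomine, 10 mol %), O2 (1 atm), DMF/THF 1:1, 23 °C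
- Reagents that add atoms: dioxygen, O=O
- Why: Salcomine‑catalysed aerobic phenol‑to‑p‑quinone oxidation oxygenates the free para C–H of a 2,3,6‑trisubstituted phenol through the Co‑superoxo/phenoxyl pathway and leaves isolated trisubstituted alkenes intact.

## Compound list

| No. | Name | SMILES | Role |
|---|---|---|---|
| 1 | Solanesol | `OC/C=C(\C)CC/C=C(\C)CC/C=C(\C)CC/C=C(\C)CC/C=C(\C)CC/C=C(\C)CC/C=C(\C)CC/C=C(\C)CCC=C(C)C` | starting material |
| 2 | Solanesyl bromide | `BrC/C=C(\C)CC/C=C(\C)CC/C=C(\C)CC/C=C(\C)CC/C=C(\C)CC/C=C(\C)CC/C=C(\C)CC/C=C(\C)CCC=C(C)C` | intermediate |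
| 3 | 1‑(Trimethylsilyl)propyne | `CC#C[Si](C)(C)C` | starting material |
| 4 | 1‑TMS‑solanesylpropyne (not isolated) | `C[Si](C)(C)C#CCC/C=C(\C)CC/C=C(\C)CC/C=C(\C)CC/C=C(\C)CC/C=C(\C)CC/C=C(\C)CC/C=C(\C)CC/C=C(\C)CCC=C(C)C` | intermediate |
| 5 | Terminal C48 enyne | `C#CCC/C=C(\C)CC/C=C(\C)CC/C=C(\C)CC/C=C(\C)CC/C=C(\C)CC/C=C(\C)CC/C=C(\C)CC/C=C(\C)CCC=C(C)C` | intermediate |
| 6 | all‑E‑Decaprenol | `OC/C=C(\C)CC/C=C(\C)CC/C=C(\C)CC/C=C(\C)CC/C=C(\C)CC/C=C(\C)CC/C=C(\C)CC/C=C(\C)CC/C=C(\C)CCC=C(C)C` | intermediate |
| 7 | all‑E‑Decaprenyl bromide | `BrC/C=C(\C)CC/C=C(\C)CC/C=C(\C)CC/C=C(\C)CC/C=C(\C)CC/C=C(\C)CC/C=C(\C)CC/C=C(\C)CC/C=C(\C)CCC=C(C)C` | intermediate |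
| 8 | 2‑Methoxy‑5‑methylphenol | `COc1ccc(C)cc1O` | starting material |
| 9 | 2‑Decaprenyl‑6‑methoxy‑3‑methylphenol | `COc1ccc(C)c(C/C=C(\C)CC/C=C(\C)CC/C=C(\C)CC/C=C(\C)CC/C=C(\C)CC/C=C(\C)CC/C=C(\C)CC/C=C(\C)CC/C=C(\C)CCC=C(C)C)c1O` | intermediate |
| 10 | 5‑Demethoxyubiquinone‑10 | `COC1=CC(=O)C(C)=C(C/C=C(\C)CC/C=C(\C)CC/C=C(\C)CC/C=C(\C)CC/C=C(\C)CC/C=C(\C)CC/C=C(\C)CC/C=C(\C)CC/C=C(\C)CCC=C(C)C)C1=O` | target |

## Summary
- **Total step count:** 6. Step 2 is a telescoped one‑pot, so the count is 7 if its desilylation is counted separately.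
- **Longest linear sequence:** 6 steps, from solanesol.

**Three steps most likely to fail**

1. **Step 5.** The risks are competing O‑alkylation and a hindered ortho site next to CH3; I expect roughly 35–50 % yield.
   - Fallback: change the disconnection to benzyl–vinyl.
   - Convert 8 to 2‑(chloromethyl)‑6‑methoxy‑3‑methylphenyl tosylate by Casnati–Skattebøl ortho‑formylation (MgCl2/Et3N/(CH2O)n), TsCl, NaBH4 and SOCl2.
   - Couple that chloride under Ni(0) directly with the vinylalane of step 3, taken before the formaldehyde quench. Detosylation then gives 9, and compounds 6 and 7 are bypassed.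
2. **Step 3.** The risks are incomplete or regio‑impure carboalumination and sluggish formaldehyde capture on a waxy C48 substrate.
   - Fallback: Biellmann sulfone C5 homologation.
   - Alkylate lithiated (E)‑PhSO2CH2C(CH3)=CHCH2OTHP with bromide 2.
   - Remove the sulfone with PdCl2(dppp)/LiEt3BH and cleave the THP to give 6. The new E alkene then comes from E‑selective SeO2 oxidation of a prenyl ether.
3. **Step 6.** The risks are poor solubility, slow turnover, and autoxidation at the doubly activated ArCH2 position.
   - Fallback: install both quinone oxygens before attaching the chain.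
   - Oxidise 8 itself to 2‑methoxy‑5‑methyl‑1,4‑benzoquinone and convert 7 to decaprenyltrimethylstannane with Me3SnLi.
   - Join the two by Naruta allylation (BF3·OEt2, −78 °C), which proceeds by 1,2‑addition at the non‑vinylogous‑ester carbonyl followed by a [3,3] shift to the adjacent C–H. Reoxidise the hydroquinone with Ag2O.
   - The regiochemistry of this addition is expected from that mechanism but would need to be confirmed by NMR.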